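## The problem

Target 14 is a flavan: a chroman ring C (O1, C2, C3, C4, C4a, C8a) fused to a phloroglucinol-type ring A and carrying a resorcinol ring B at C2 (TBS = tert-butyldimethylsilyl and prenyl = 3-methylbut-2-en-1-yl throughout). The three oxygens of ring A are all different: O1 is in the ring, C5 carries a free hydroxyl and C7 a methyl ether. The prenyl chain sits at C8, between O1 and the methoxy group, so ring A must be desymmetrised and the chain placed at one defined carbon. C2 (S) is the only stereocentre; nothing else in the molecule can direct it, so a chiral catalyst has to set it. C2 is also a benzylic ether carbon on a 2,4-dioxygenated ring, so it can be lost again by C2–O1 heterolysis under acid or, once the ring B phenols are free, by quinone methide formation under base. The prenyl alkene excludes strong acid, alkene-seeking π-acids and unselective hydrogenation, and the three phenols need protecting groups that come off near neutrality. The opening for the plan is that C3 and C4 are two unsubstituted carbons between C4a and C2. They can be made as a C3=C4 alkene from a vinyl group on C4a and a vinyl group on C2 once the O1–C2 ether and its stereocentre exist, and that cis-disubstituted alkene can then be saturated beside the trisubstituted prenyl alkene.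

## Retrosynthesis

**14 to 13 (three O–Si bonds).** The phenols at C5, C2' and C4' are masked as TBS ethers in chroman 13. Benzyl ethers would need hydrogenolysis, which the prenyl alkene and the benzylic C2–O1 bond would not survive. Acetals would need acid at the ionisable C2, and aryl esters would transfer their acyl groups to the aryloxide used earlier. The forward step only asks for fluoride buffered so that no ring B phenoxide persists.

**13 to 12 (C3–C4 saturation).** The bridge is traced to the C3=C4 alkene of 2H-chromene 12. Unsaturation at C3=C4 keeps C2 tetrahedral and configured, unlike a flav-2-ene or flavylium level. It also avoids the C4 carbonyl of a flavanone, whose removal from an electron-rich benzylic position is awkward. The forward reaction must reduce a cis-disubstituted styrenic alkene and spare the prenyl alkene, without hydrogenolysis at C2.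

**12 to 11 (C3=C4, the key cut).** Cutting the alkene opens ring C to ether 11, which has a vinyl group on C4a and a vinyl group on C2. The neighbouring cuts are less attractive here. Closing O1–C2 last would mean a substitution or oxa-Michael addition at the ionisable benzylic carbon. Closing C4–C4a last would mean Friedel–Crafts or π-acid chemistry next to the prenyl group. Metathesis is neutral and leaves C2 alone. The precursor has lost the ring and is an acyclic diaryl-type ether. The forward step needs chemoselectivity among three alkenes.

**11 to 5 and 10 (O1–C2).** This cut halves the molecule into vinylphenol 5 (ring A) and linear cinnamyl carbonate 10 (ring B) and is where C2 is set, by iridium-catalysed asymmetric allylic etherification. Etherifying aldehyde 4 and methylenating afterwards was weighed. Its aryloxide is a weaker nucleophile and a better leaving group, so the branched ether would be more prone to re-ionise on the catalyst. 2-Vinylphenols, by contrast, are an established nucleophile class for this reaction. The forward step must give the branched isomer, control the allyl face, and attack through oxygen and not through the electron-rich ring carbon.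

**5 to 4, 3, and to 1 and 2 (C=C, O–Si, C3–prenyl).** The vinyl group comes from the formyl group of 4 by methylenation, the silyl ether from diol 3, and the prenyl group from C-alkylation of symmetric aldehyde 1 with bromide 2. Prenylating first uses the symmetry of 1 (C3 and C5 are equivalent). The new chain then shields its neighbouring hydroxyl, so the bulky silyl chloride is steered to the other one.

**10 to 9, 8, 7 and 6.** The carbonate is traced through allylic alcohol 9 and cinnamate 8 to silylated aldehyde 7 and 2,4-dihydroxybenzaldehyde 6. A linear (E)-carbonate is wanted because the iridium catalyst converts it cleanly into the branched ether, whereas a racemic branched carbonate would bring memory effects.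

## Roads not taken

**Alternative 1:** The cut removes C4–C4a and O1–C8a together. Ring C would come from 1-iodo-3-methoxy-5-(methoxymethoxy)-2-prenylbenzene (A1) and (S)-2-[2,4-bis(methoxymethoxy)phenyl]oxetane (A2). With Pd(OAc)2, a phosphine, norbornene and Cs2CO3, the aryl–norbornyl palladacycle of divalent palladium would form at the free ortho position of A1 and open A2 at its CH2 terminus. After norbornene extrusion the tethered alkoxide would couple at the ipso carbon to give chroman A3, (S)-2-[2,4-bis(methoxymethoxy)phenyl]-7-methoxy-5-(methoxymethoxy)-8-prenylchroman.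

- Merits: two bonds form in one convergent step, the prenyl group usefully blocks the second ortho position, and the stereocentre arrives preformed and does not react. The product is already a chroman, so no alkene has to be reduced beside the prenyl group. On step count and on that selectivity problem this road is better than the chosen one.
- Weak points: oxetanes are far less developed partners in this manifold than epoxides or aziridines. A2 is a strained benzylic ether on a 2,4-dialkoxyphenyl ring and may open at the benzylic carbon or ionise under the hot, Lewis-acidic conditions, giving the wrong connectivity or eroding the configuration. A1 needs the prenyl group between iodine and methoxy with no phenol to direct it. The acetals need acid at the end, which endangers C2 and the prenyl alkene.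
- Comparison: against the shorter sequence the chosen plan sets two ring-building events that are each established on this substrate class, a neutral key step and a fluoride deprotection.

**Alternative 2:** The cut removes C3–C4 and O1–C2. 3-(tert-Butyldimethylsilyloxy)-2-(hydroxymethyl)-5-methoxy-6-prenylphenol (A4), the NaBH4 reduction product of aldehyde 4, would be dehydrated by a chiral BINOL-derived phosphoric acid. The resulting ortho-quinone methide, 3-(tert-butyldimethylsilyloxy)-5-methoxy-2-methylidene-6-prenylcyclohexa-3,5-dien-1-one (A5), would undergo oxa-[4+2] cycloaddition with 5-(tert-butyldimethylsilyloxy)-2-vinylphenol (A6). The product is (S)-5-(tert-butyldimethylsilyloxy)-2-[4-(tert-butyldimethylsilyloxy)-2-hydroxyphenyl]-7-methoxy-8-prenylchroman (A7).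

- Merits: both ring bonds and the stereocentre form in one catalytic step at the chroman oxidation level. The ring A partner is one step from 4. The free ortho hydroxyl of A6, which the target needs anyway, is the group that binds the catalyst. This is the shortest road of all and needs no alkene reduction.
- Weak points: A5 has no substituent on the methide carbon, so it is less stabilised and more prone to self-condensation than the aryl-substituted methides on which this asymmetric cycloaddition rests. With C4 unsubstituted, the catalyst must control the styrene face alone. In A4 the hydroxyl that becomes O1 is ortho to the prenyl chain, and Brønsted acid invites its cyclisation to a 2,2-dimethylchroman. A6 can dimerise under acid, and A7, with a free ortho phenol on ring B, can re-ionise at C2 under the acid and lose its configuration.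
- Comparison: the chosen plan is longer. It sets against this a separation of stereocentre formation from ring closure, both under non-acidic conditions that the ortho-prenyl phenol and the ionisable C2 tolerate.

**Alternative 3:** The cut is C4–C4a alone. The ether (S)-1-[2,4-bis(pivaloyloxy)phenyl]prop-2-yn-1-yl 3-methoxy-5-(pivaloyloxy)-2-prenylphenyl ether (A8) would be treated with the monovalent gold complex Ph3PAuNTf2. C4a attacks the activated alkyne terminus in 6-endo mode to give (S)-2-[2,4-bis(pivaloyloxy)phenyl]-7-methoxy-5-(pivaloyloxy)-8-prenyl-2H-chromene (A9).

- Merits: the cyclisation is an isomerisation with no by-product. The prenyl group blocks the other ortho position, so the regiochemistry on ring A is fixed. Ring A needs no formyl or vinyl carbon, which saves the methylenation. In these respects it is as good as or better than the chosen plan.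
- Weak points: a cationic π-acid also activates the electron-rich prenyl alkene, so enyne cycloisomerisation between the alkyne and the prenyl group competes. The propargylic, benzylic C2–O1 bond of A8 can ionise on gold or trace acid, which is why the deactivating pivalates are needed. The pivalate at C5 in turn deactivates the ring that must attack. Pivalate removal at the end requires base or hydride, which produces the ring B phenoxides that threaten C2. A9 is at the same oxidation level as 12, so the selective alkene reduction remains. A8 itself needs an asymmetric propargylic etherification, so the step count to the cyclisation substrate is no lower.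
- Comparison: the chosen plan sets against the atom economy a ruthenium carbene that ignores trisubstituted alkenes and arenes, and silyl ethers that leave under buffered fluoride.

Key step: step 9

Assumption: the (Sa,S,S) enantiomer of the phosphoramidite in step 8 is taken to direct the aryloxide to the allyl face that gives (S)-11, as is usual for this ligand family. If the sense is the reverse, the (Ra,R,R) ligand is used and nothing else changes.

## Route

Step 1
Reactants: 1 2,6-dihydroxy-4-methoxybenzaldehyde; 2 prenyl bromide (1-bromo-3-methylbut-2-ene)
Product: 3 2,6-dihydroxy-4-methoxy-3-prenylbenzaldehyde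
Conditions: 2 (0.9 equiv), KOH (10% aq.), 0 °C to rt; cold aq. NH4Cl quench
Reagents that add atoms: none
Why: C-alkylation of a phloroglucinol-type phenoxide in water, where hydrogen bonding to oxygen favours attack through carbon; C3 and C5 of 1 are equivalent, so mono-C-prenylation can give only one constitutional isomer, and a slight deficit of 2 limits double alkylation.

Step 2
Reactants: 3 2,6-dihydroxy-4-methoxy-3-prenylbenzaldehyde
Product: 4 6-(tert-butyldimethylsilyloxy)-2-hydroxy-4-methoxy-3-prenylbenzaldehyde
Conditions: TBSCl (1.05 equiv), imidazole, CH2Cl2, −20 °C to 0 °C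
Reagents that add atoms: tert-butyldimethylsilyl chloride, CC(C)(C)[Si](C)(C)Cl
Why: Site-selective silylation under steric control: the 6-hydroxyl has a free ortho position, whereas the 2-hydroxyl lies between the formyl and prenyl groups, so the bulky chlorosilane should take the 6-oxygen.

Step 3
Reactants: 4 6-(tert-butyldimethylsilyloxy)-2-hydroxy-4-methoxy-3-prenylbenzaldehyde
Product: 5 3-(tert-butyldimethylsilyloxy)-5-methoxy-6-prenyl-2-vinylphenol
Conditions: Ph3PCH3Br (2.5 equiv), KN(SiMe3)2 (2.4 equiv), THF, 0 °C to rt
Reagents that add atoms: methyltriphenylphosphonium bromide, C[P+](c1ccccc1)(c1ccccc1)c1ccccc1.[Br-]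
Why: Wittig methylenation; salicylaldehydes are converted into 2-vinylphenols with excess ylide, one equivalent being spent on the phenol, and the non-nucleophilic amide base leaves the aryl silyl ether alone.

Step 4
Reactants: 6 2,4-dihydroxybenzaldehyde
Product: 7 2,4-bis(tert-butyldimethylsilyloxy)benzaldehyde
Conditions: TBSCl (2.4 equiv), imidazole, DMF, rt
Reagents that add atoms: tert-butyldimethylsilyl chloride, CC(C)(C)[Si](C)(C)Cl
Why: Standard silylation of both phenols; the silyl ethers are weaker donors than alkyl ethers, which tempers ionisation at the future C2.

Step 5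
Reactants: 7 2,4-bis(tert-butyldimethylsilyloxy)benzaldehyde
Product: 8 ethyl (E)-3-[2,4-bis(tert-butyldimethylsilyloxy)phenyl]prop-2-enoate
Conditions: Ph3P=CHCO2Et (1.2 equiv), toluene, 80 °C
Reagents that add atoms: ethyl (triphenylphosphoranylidene)acetate, CCOC(=O)C=P(c1ccccc1)(c1ccccc1)c1ccccc1
Why: Wittig olefination with a stabilised ylide gives the (E)-cinnamate under neutral, salt-free conditions that the aryl silyl ethers tolerate.

Step 6
Reactants: 8 ethyl (E)-3-[2,4-bis(tert-butyldimethylsilyloxy)phenyl]prop-2-enoate
Product: 9 (E)-3-[2,4-bis(tert-butyldimethylsilyloxy)phenyl]prop-2-en-1-ol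
Conditions: i-Bu2AlH (2.3 equiv), CH2Cl2, −78 °C
Reagents that add atoms: none
Why: 1,2-Reduction of the conjugated ester to the allylic alcohol by the aluminium hydride at low temperature, with the alkene geometry retained.

Step 7
Reactants: 9 (E)-3-[2,4-bis(tert-butyldimethylsilyloxy)phenyl]prop-2-en-1-ol
Product: 10 tert-butyl (E)-3-[2,4-bis(tert-butyldimethylsilyloxy)phenyl]prop-2-en-1-yl carbonate
Conditions: Boc2O (1.3 equiv), DMAP (cat.), CH2Cl2, 0 °C to rt
Reagents that add atoms: di-tert-butyl dicarbonate, CC(C)(C)OC(=O)OC(=O)OC(C)(C)C
Why: DMAP-catalysed O-acylation of a primary allylic alcohol; the tert-butyl carbonate is chosen because the tert-butoxide it releases in step 8 is too hindered to compete as a nucleophile.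

Step 8
Reactants: 5 3-(tert-butyldimethylsilyloxy)-5-methoxy-6-prenyl-2-vinylphenol; 10 tert-butyl (E)-3-[2,4-bis(tert-butyldimethylsilyloxy)phenyl]prop-2-en-1-yl carbonate
Product: 11 (S)-1-[2,4-bis(tert-butyldimethylsilyloxy)phenyl]prop-2-en-1-yl 3-(tert-butyldimethylsilyloxy)-5-methoxy-6-prenyl-2-vinylphenyl ether
Conditions: [Ir(cod)Cl]2 (2 mol %), (Sa,S,S)-(1,1'-binaphthalene-2,2'-diyl) N,N-bis[1-(2-methoxyphenyl)ethyl]phosphoramidite (4 mol %), n-PrNH2 pre-activation, K3PO4 (20 mol %), THF, rt to 40 °C
Reagents that add atoms: none
Why: Iridium-catalysed asymmetric allylic etherification: the cyclometalated monovalent iridium phosphoramidite complex ionises 10 to a π-allyl complex of trivalent iridium, and the aryloxide of 5 attacks the aryl-bearing terminus on the face away from the metal, giving the branched ether; the ligand fixes which allyl face is bound and so sets C2 as (S). 2-Vinylphenols and ortho-substituted cinnamyl carbonates are known partners for this catalyst family, and the tert-butoxide released with CO2 regenerates the aryloxide.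

Step 9
Reactants: 11 (S)-1-[2,4-bis(tert-butyldimethylsilyloxy)phenyl]prop-2-en-1-yl 3-(tert-butyldimethylsilyloxy)-5-methoxy-6-prenyl-2-vinylphenyl ether
Product: 12 (S)-2-[2,4-bis(tert-butyldimethylsilyloxy)phenyl]-5-(tert-butyldimethylsilyloxy)-7-methoxy-8-prenyl-2H-chromene
Conditions: second-generation Grubbs catalyst RuCl2(=CHPh)(PCy3)(H2IMes) (5 mol %), degassed CH2Cl2 (0.01 M), 40 °C
Reagents that add atoms: none
Why: Ring-closing olefin metathesis: after loss of PCy3 the 14-electron ruthenium benzylidene undergoes [2+2] cycloaddition and cycloreversion with the monosubstituted allyl alkene at C2, the new alkylidene adds across the C4a vinyl group, and retro-[2+2] of the ruthenacyclobutane releases the C3=C4 alkene and Ru=CH2, which carries the cycle and ends as ethylene. The closest known reaction type is the closure of allyl 2-vinylphenyl ethers, including enantioenriched 1-arylallyl ethers, to 2H-chromenes with this catalyst. Ring C closes as a six-membered ring by joining the two terminal alkene carbons, which leaves a necessarily cis endocyclic alkene conjugated with ring A. No stereocentre is formed; C2 is a tetrahedral spectator whose four bonds are untouched, and the neutral, non-ionising medium keeps the benzylic allylic ether from heterolysis, so the configuration from step 8 is carried over. The selectivity needed is among three alkenes: the trisubstituted prenyl alkene is a slow partner and could only close a seven-membered benzoxepine with loss of isobutene, whereas the six-membered closure joins two monosubstituted alkenes. Initiation at the hindered styrene would give an ortho-alkoxy-chelated benzylidene that closes onto the same allyl group, so both entry points lead to 12. High dilution holds back intermolecular cross-metathesis, and escaping ethylene makes the closure irreversible in practice.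

Step 10
Reactants: 12 (S)-2-[2,4-bis(tert-butyldimethylsilyloxy)phenyl]-5-(tert-butyldimethylsilyloxy)-7-methoxy-8-prenyl-2H-chromene
Product: 13 (S)-2-[2,4-bis(tert-butyldimethylsilyloxy)phenyl]-5-(tert-butyldimethylsilyloxy)-7-methoxy-8-prenylchroman
Conditions: 2-nitrobenzenesulfonyl hydrazide (excess, in portions), Et3N, CH2Cl2, rt
Reagents that add atoms: none
Why: Diimide reduction by concerted syn transfer of two hydrogens; the rate falls steeply with alkene substitution, so the cis-disubstituted C3=C4 alkene should be reduced before the trisubstituted prenyl alkene. No metal is present, so the benzylic C2–O1 bond is not hydrogenolysed and C2 is untouched.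

Step 11
Reactants: 13 (S)-2-[2,4-bis(tert-butyldimethylsilyloxy)phenyl]-5-(tert-butyldimethylsilyloxy)-7-methoxy-8-prenylchroman
Product: 14 (S)-2-(2,4-dihydroxyphenyl)-5-hydroxy-7-methoxy-8-prenylchroman (CNP0115018.1)
Conditions: Bu4NF (3.3 equiv), AcOH (3.3 equiv), THF, 0 °C, under argon
Reagents that add atoms: none
Why: Fluoride cleavage of aryl silyl ethers driven by Si–F bond formation; acetic acid protonates each phenoxide as it forms, so no ring B phenoxide can expel O1 from C2 (quinone methide formation), which would racemise the stereocentre.

## Compound list

1 | 2,6-dihydroxy-4-methoxybenzaldehyde | COc1cc(O)c(C=O)c(O)c1 | starting material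
2 | prenyl bromide (1-bromo-3-methylbut-2-ene) | CC(C)=CCBr | starting material
3 | 2,6-dihydroxy-4-methoxy-3-prenylbenzaldehyde | COc1cc(O)c(C=O)c(O)c1CC=C(C)C | intermediate
4 | 6-(tert-butyldimethylsilyloxy)-2-hydroxy-4-methoxy-3-prenylbenzaldehyde | COc1cc(O[Si](C)(C)C(C)(C)C)c(C=O)c(O)c1CC=C(C)C | intermediate
5 | 3-(tert-butyldimethylsilyloxy)-5-methoxy-6-prenyl-2-vinylphenol | COc1cc(O[Si](C)(C)C(C)(C)C)c(C=C)c(O)c1CC=C(C)C | intermediate
6 | 2,4-dihydroxybenzaldehyde | O=Cc1ccc(O)cc1O | starting material
7 | 2,4-bis(tert-butyldimethylsilyloxy)benzaldehyde | O=Cc1ccc(O[Si](C)(C)C(C)(C)C)cc1O[Si](C)(C)C(C)(C)C | intermediate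
8 | ethyl (E)-3-[2,4-bis(tert-butyldimethylsilyloxy)phenyl]prop-2-enoate | CCOC(=O)/C=C/c1ccc(O[Si](C)(C)C(C)(C)C)cc1O[Si](C)(C)C(C)(C)C | intermediate
9 | (E)-3-[2,4-bis(tert-butyldimethylsilyloxy)phenyl]prop-2-en-1-ol | OC/C=C/c1ccc(O[Si](C)(C)C(C)(C)C)cc1O[Si](C)(C)C(C)(C)C | intermediate
10 | tert-butyl (E)-3-[2,4-bis(tert-butyldimethylsilyloxy)phenyl]prop-2-en-1-yl carbonate | CC(C)(C)OC(=O)OC/C=C/c1ccc(O[Si](C)(C)C(C)(C)C)cc1O[Si](C)(C)C(C)(C)C | intermediate
11 | (S)-1-[2,4-bis(tert-butyldimethylsilyloxy)phenyl]prop-2-en-1-yl 3-(tert-butyldimethylsilyloxy)-5-methoxy-6-prenyl-2-vinylphenyl ether | COc1cc(O[Si](C)(C)C(C)(C)C)c(C=C)c(c1CC=C(C)C)O[C@H](c1ccc(O[Si](C)(C)C(C)(C)C)cc1O[Si](C)(C)C(C)(C)C)C=C | intermediate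
12 | (S)-2-[2,4-bis(tert-butyldimethylsilyloxy)phenyl]-5-(tert-butyldimethylsilyloxy)-7-methoxy-8-prenyl-2H-chromene | COc1cc(O[Si](C)(C)C(C)(C)C)c2c(c1CC=C(C)C)O[C@H](c1ccc(O[Si](C)(C)C(C)(C)C)cc1O[Si](C)(C)C(C)(C)C)C=C2 | intermediate
13 | (S)-2-[2,4-bis(tert-butyldimethylsilyloxy)phenyl]-5-(tert-butyldimethylsilyloxy)-7-methoxy-8-prenylchroman | COc1cc(O[Si](C)(C)C(C)(C)C)c2c(c1CC=C(C)C)O[C@H](c1ccc(O[Si](C)(C)C(C)(C)C)cc1O[Si](C)(C)C(C)(C)C)CC2 | intermediate
14 | (S)-2-(2,4-dihydroxyphenyl)-5-hydroxy-7-methoxy-8-prenylchroman (CNP0115018.1) | COc1cc(O)c2c(c1CC=C(C)C)O[C@H](c1ccc(O)cc1O)CC2 | target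

## Step count and least certain steps

Total: 11 steps. Longest linear sequence: 8 steps (6 to 14 through steps 4 to 11). The ring A branch (steps 1 to 3) joins at step 8.

**Step 9 (key step).** The prenyl alkene may be drawn into the metathesis, either by closure of the seven-membered ring with loss of isobutene or by exchange of its isopropylidene terminus. Turnover may be slow because the styrene is flanked by two ortho oxygens and can hold the ruthenium as a chelated benzylidene. Ruthenium hydrides from catalyst decay may also migrate the alkenes. The fallback builds ring C without metathesis, by an amine-catalysed oxa-Michael/aldol condensation; it sets out from 9 and 4 and comes back at 12.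
- Oxidation of 9 with MnO2 in CH2Cl2 gives (E)-3-[2,4-bis(tert-butyldimethylsilyloxy)phenyl]prop-2-enal F7.
- F7 and salicylaldehyde 4 are condensed under a diarylprolinol trimethylsilyl ether with a carboxylic acid co-catalyst, using the catalyst enantiomer that delivers the required configuration. This gives (R)-2-[2,4-bis(tert-butyldimethylsilyloxy)phenyl]-5-(tert-butyldimethylsilyloxy)-7-methoxy-8-prenyl-2H-chromene-3-carbaldehyde F8. F8 has the same spatial arrangement at C2 as 12; it is named (R) only because the formyl-bearing C3 outranks the aryl group.
- Decarbonylation with stoichiometric RhCl(PPh3)3 in hot toluene (Tsuji–Wilkinson decarbonylation) removes the formyl group and rejoins the route at 12.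

**Step 8.** Branched selectivity and enantiomeric purity may erode through reversible ionisation of the electron-rich ether on the catalyst. The hindered, di-ortho-substituted aryloxide may attack slowly. Attack may also occur through the ring carbon para to the oxygen instead of through oxygen. The fallback separates the stereocentre from the metal–allyl chemistry; it sets out from 7 and 5 and comes back at 11.
- Catalytic enantioselective addition of Zn(CH=CH2)2 to aldehyde 7 under a chiral β-amino alcohol ligand, with the ligand enantiomer chosen for the (R)-carbinol, gives (R)-1-[2,4-bis(tert-butyldimethylsilyloxy)phenyl]prop-2-en-1-ol F6.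
- Mitsunobu etherification of phenol 5 with F6 (PPh3, diisopropyl azodicarboxylate, toluene, low temperature) proceeds with inversion at the carbinol carbon and gives 11. The same ionisation tendency limits this reaction too, so low temperature and a non-polar solvent are essential.

**Step 1.** Double C-alkylation, O-alkylation and acid-induced cyclisation of the product on work-up may leave little mono-C-prenylated material. The fallback brings the chain in through oxygen and a sigmatropic shift; it sets out from 1 and comes back at 3.
- Mono-O-allylation (allyl bromide, K2CO3, acetone) gives 2-(allyloxy)-6-hydroxy-4-methoxybenzaldehyde F1.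
- Aromatic Claisen rearrangement (N,N-diethylaniline, about 190 °C) moves the allyl group to the only free ortho carbon and gives 3-allyl-2,6-dihydroxy-4-methoxybenzaldehyde F2.
- Cross-metathesis of F2 with 2-methyl-2-butene under RuCl2(=CHPh)(PCy3)(H2IMes) converts allyl into prenyl and gives 3.

**Step 2.** The silyl chloride may fail to discriminate between the two hydroxyls, or silylate both. The fallback places the silyl group while the ring is still symmetric, and the rearrangement then fixes which oxygen is free; it sets out from 1, comes back at 4, and replaces steps 1 and 2.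
- Monosilylation of 1 (TBSCl, imidazole) gives 2-(tert-butyldimethylsilyloxy)-6-hydroxy-4-methoxybenzaldehyde F3.
- Mitsunobu allylation of the remaining phenol (allyl alcohol, PPh3, diisopropyl azodicarboxylate) gives 2-(allyloxy)-6-(tert-butyldimethylsilyloxy)-4-methoxybenzaldehyde F4.
- Claisen rearrangement gives 3-allyl-6-(tert-butyldimethylsilyloxy)-2-hydroxy-4-methoxybenzaldehyde F5, in which the free hydroxyl is necessarily the one next to the allyl group.
- Cross-metathesis with 2-methyl-2-butene under RuCl2(=CHPh)(PCy3)(H2IMes) gives 4.

**Step 10.** The prenyl alkene may be over-reduced before the hindered C3=C4 alkene is consumed, since diimide discriminates by substitution only moderately. The fallback replaces group transfer by coordination-gated homogeneous hydrogenation: 12 is hydrogenated with RhCl(PPh3)3 (cat.) under H2 in benzene–ethanol. This catalyst binds and reduces cis-disubstituted alkenes far faster than trisubstituted ones and does not cleave benzylic ethers. The fallback sets out from 12, comes back at 13 and makes no new compound (F0).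

## Further compounds

F1 | step 1 | 2-(allyloxy)-6-hydroxy-4-methoxybenzaldehyde | C=CCOc1cc(OC)cc(O)c1C=O
F2 | step 1 | 3-allyl-2,6-dihydroxy-4-methoxybenzaldehyde | C=CCc1c(OC)cc(O)c(C=O)c1O
F3 | step 2 | 2-(tert-butyldimethylsilyloxy)-6-hydroxy-4-methoxybenzaldehyde | COc1cc(O)c(C=O)c(O[Si](C)(C)C(C)(C)C)c1
F4 | step 2 | 2-(allyloxy)-6-(tert-butyldimethylsilyloxy)-4-methoxybenzaldehyde | C=CCOc1cc(OC)cc(O[Si](C)(C)C(C)(C)C)c1C=O
F5 | step 2 | 3-allyl-6-(tert-butyldimethylsilyloxy)-2-hydroxy-4-methoxybenzaldehyde | C=CCc1c(OC)cc(O[Si](C)(C)C(C)(C)C)c(C=O)c1O
F6 | step 8 | (R)-1-[2,4-bis(tert-butyldimethylsilyloxy)phenyl]prop-2-en-1-ol | C=C[C@@H](O)c1ccc(O[Si](C)(C)C(C)(C)C)cc1O[Si](C)(C)C(C)(C)C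
F7 | step 9 | (E)-3-[2,4-bis(tert-butyldimethylsilyloxy)phenyl]prop-2-enal | O=C/C=C/c1ccc(O[Si](C)(C)C(C)(C)C)cc1O[Si](C)(C)C(C)(C)C
F8 | step 9 | (R)-2-[2,4-bis(tert-butyldimethylsilyloxy)phenyl]-5-(tert-butyldimethylsilyloxy)-7-methoxy-8-prenyl-2H-chromene-3-carbaldehyde | COc1cc(O[Si](C)(C)C(C)(C)C)c2c(c1CC=C(C)C)O[C@H](c1ccc(O[Si](C)(C)C(C)(C)C)cc1O[Si](C)(C)C(C)(C)C)C(C=O)=C2
F0 | step 10 | none | none
A1 | alternative 1 | 1-iodo-3-methoxy-5-(methoxymethoxy)-2-prenylbenzene | COc1cc(OCOC)cc(I)c1CC=C(C)C
A2 | alternative 1 | (S)-2-[2,4-bis(methoxymethoxy)phenyl]oxetane | COCOc1ccc([C@@H]2CCO2)c(OCOC)c1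
A3 | alternative 1 | (S)-2-[2,4-bis(methoxymethoxy)phenyl]-7-methoxy-5-(methoxymethoxy)-8-prenylchroman | COc1cc(OCOC)c2c(c1CC=C(C)C)O[C@H](c1ccc(OCOC)cc1OCOC)CC2
A4 | alternative 2 | 3-(tert-butyldimethylsilyloxy)-2-(hydroxymethyl)-5-methoxy-6-prenylphenol | COc1cc(O[Si](C)(C)C(C)(C)C)c(CO)c(O)c1CC=C(C)C
A5 | alternative 2 | 3-(tert-butyldimethylsilyloxy)-5-methoxy-2-methylidene-6-prenylcyclohexa-3,5-dien-1-one | C=C1C(O[Si](C)(C)C(C)(C)C)=CC(OC)=C(CC=C(C)C)C1=O
A6 | alternative 2 | 5-(tert-butyldimethylsilyloxy)-2-vinylphenol | C=Cc1ccc(O[Si](C)(C)C(C)(C)C)cc1O
A7 | alternative 2 | (S)-5-(tert-butyldimethylsilyloxy)-2-[4-(tert-butyldimethylsilyloxy)-2-hydroxyphenyl]-7-methoxy-8-prenylchroman | COc1cc(O[Si](C)(C)C(C)(C)C)c2c(c1CC=C(C)C)O[C@H](c1ccc(O[Si](C)(C)C(C)(C)C)cc1O)CC2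
A8 | alternative 3 | (S)-1-[2,4-bis(pivaloyloxy)phenyl]prop-2-yn-1-yl 3-methoxy-5-(pivaloyloxy)-2-prenylphenyl ether | COc1cc(OC(=O)C(C)(C)C)cc(c1CC=C(C)C)O[C@H](c1ccc(OC(=O)C(C)(C)C)cc1OC(=O)C(C)(C)C)C#C
A9 | alternative 3 | (S)-2-[2,4-bis(pivaloyloxy)phenyl]-7-methoxy-5-(pivaloyloxy)-8-prenyl-2H-chromene | COc1cc(OC(=O)C(C)(C)C)c2c(c1CC=C(C)C)O[C@H](c1ccc(OC(=O)C(C)(C)C)cc1OC(=O)C(C)(C)C)C=C2
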